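## Structural features

The target is a linear trimer of three six-membered carbocycles joined by two methylene bridges: ring A is a dearomatised 2-acetyl-3,5-dihydroxycyclohexa-2,5-dienone (a cyclic β-triketone), ring B is a fully substituted butanoylphloroglucinol, and ring C is a butanoylphloroglucinol fused to a 2,2-dimethyl-2H-pyran, that is an 8-butanoyl-5,7-dihydroxy-2,2-dimethylchromene bridged at C6. The only stereocentre is the quaternary C4 of ring A, which carries a methyl group and an (E)-geranyl chain; it has no stereogenic neighbour and is stereogenic only because its two ring flanks differ (C3 lies next to the acetylated C2, C5 next to the bridged C6). Fragile groups are the chromene olefin and the two trisubstituted geranyl olefins (acid, electrophiles, oxidants), the enolised triketone (loss of the acetyl group), the electron-rich polyphenol rings (oxidation in base) and the methylene bridges (fragment exchange in strong base). The real difficulty is regiochemical: two identical butanoylphloroglucinol units must be told apart, the pyran oxygen of ring C must be the hydroxyl ortho to butanoyl and not the more reactive one para to it, and ring B must be bridged to two different partners. Rings B and C together form a symmetric methylenebis(butanoylphloroglucinol) in which the two hydroxyls para to the butanoyl groups face each other across the bridging CH2. The key step exploits this: tying these two oxygens into an eight-membered dioxasilocine leaves, next to the free aromatic CH of each ring, only a hydroxyl ortho to butanoyl, so condensation with a C5 enal and oxa-6π closure can give only the correctly oriented chromene.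

## Logic of the disconnections

19 to 18. The two phenolic oxygens flanking the ring B–ring C methylene are joined again through silicon; the bonds concerned are the two O–Si bonds of 18. The cut comes last so that the tether needed earlier also serves as the only protecting group during the final bridging, which saves separate protection steps. The forward step needs a fluoride-mediated Si–O cleavage mild enough for the chromene olefin, the geranyl olefins and the enolised triketone.

18 to 8, 14 and 15. The two C–C bonds at the methylene between C6 of ring A and the last free carbon of ring B are cut; the carbon itself is traced to 15. This is the most convergent cut: it separates the only stereocentre (in 14) from the whole regiochemical problem (in 8). The forward step must be cross-selective, so the one-carbon unit is attached first to 8, whose single free aromatic carbon leaves no choice, and only then offered to 14.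

14 to 13, and 13 to 11 and 12. No bond is cut between 14 and 13; the stereocentre is allowed to be racemic, because the two faces of the planar precursor differ only through substituents remote from the reacting carbon and no dependable reagent control is at hand. In 13 the bond between the quaternary ring carbon and C1 of the C10 chain is cut, which returns the ring to the aromatic state and the chain to 12. The gain is that ring A with its oxygens, acetyl group and methyl group comes from one simple arene. The forward alkylation must occur at the methyl-bearing ring carbon, not at the unsubstituted one or at oxygen, and must leave the (E)-olefin untouched.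

11 to 9 and 10. The aryl–acetyl bond is cut. The two unsubstituted ring carbons of 9 are equivalent, so the forward acylation has only to stop after one acyl group.

8 to 5 and 6 (key disconnection). The C4a–C4 and O1–C2 bonds of the pyran ring are cut. This removes the five-carbon unit as 6 and restores the free aromatic CH and the free hydroxyl ortho to butanoyl on one ring of 5. The cut is made here because 5 holds both phloroglucinol rings already joined and already shielded at the wrong oxygen, so one annulation delivers the complete ring B–ring C unit. The forward step demands closure only onto the hydroxyl ortho to butanoyl (secured by the tether) and reaction of only one of the two equivalent rings (secured only by stoichiometry and recycling).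

5 to 3 and 4. The two O–Si bonds of the eight-membered ring are cut, which reveals a symmetric hexaphenol. The forward silylation must choose, among three kinds of hydroxyl, the pair para to the butanoyl groups, and must close a ring rather than link two molecules.

3 to 1 and 2. The two aryl–CH2 bonds are cut, giving two molecules of 1 and one molecule of 2. The halves are identical, so there is no cross-selectivity problem. The forward step has only to stop at the dimer, since 3 still has two nucleophilic ring carbons.

## Other disconnections considered

Alternative 1: The cut lies inside ring C, at the C8–acyl and C7–O bonds, so the butanoyl group and its neighbouring hydroxyl arrive together.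
- **Forward key step:** CsF converts the 8-trimethylsilyl 7-triflate A1 into the aryne A2. The carboxylate of butanoic acid A3 adds through oxygen to C7, and the C8 aryl anion takes the acyl group through a four-membered intermediate, giving the ortho-hydroxyaryl ketone A4.
- **In its favour:** the inductive effect of the pyran oxygen on C8a steers the nucleophile to C7 and the acyl group to C8, so no tether is needed. No statistical differentiation of two identical rings arises at this stage.
- **Against it here:** A1 is itself a multistep target (differentiation of two phenolic oxygens, ortho-silylation, triflation). Protonation of the aryl anion before the acyl shift would end the sequence at simple O-arylation. After removal of the methoxymethyl group the ring C monomer (A12, see Alternative 3) must still be bridged to 1 and then to 14 by two cross-selective couplings. The first of these meets the two equivalent free carbons of 1 and is as statistical as the mono-annulation of the chosen plan.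
- **Comparison:** on the regiochemistry of ring C the alternative is the equal of the chosen plan and arguably the better, because it rests on an intrinsic electronic bias and not on a protecting group surviving the conditions. Mechanistically it is an anionic addition and acyl shift instead of a condensation and pericyclic closure. In step economy it is the worse: the chosen plan reaches the whole ring B–ring C unit 8 in three steps from 1, with a homodimerisation in place of a cross-coupling.

Alternative 2: The cut lies in ring A at C5–C6 and C2–C3, which leads back to pentane-2,4-dione A8 and a quaternary malonic acid derivative that already holds the stereocentre.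
- **Forward key step:** the prochiral diester A5 would be desymmetrised (for example by an esterase) to the half-ester A6, whose free acid is converted into the acyl imidazole A7. The dianion of A8 is acylated at its terminal carbon by the imidazolide, and its central carbon then closes on the methyl ester (Claisen, then Dieckmann-type condensation). The product A9 is identical with 14.
- **In its favour:** the positions of acetyl, methyl and geranyl follow from connectivity, and the configuration is set before the ring exists. On regiocontrol and stereocontrol of ring A this alternative is the better, since no material is lost in a resolution.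
- **Against it here:** the enantiomeric purity rests entirely on desymmetrising a lipophilic, congested diester. The dianion must attack a neopentyl-type acyl imidazole and not merely transfer a proton. Closure through oxygen competes with closure through carbon. Any reversible loss of the acetyl group would remove the difference between the two flanks of the quaternary carbon and erase the configuration.
- **Comparison:** both plans deliver the same monomer. The alternative builds the ring by two ionic C–C condensations, whereas the chosen plan alkylates an existing arene and separates enantiomers. The step count is about equal. The alternative leaves the ring B–ring C problem untouched and could replace steps 4 to 6 without changing the key step.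

Alternative 3: The cut is the C5–C6 bond of ring C, which turns the aromatic ring into an open 1,3-diketone ester and, one step further back, into the bicyclic lactone A10.
- **Forward key step:** Mg(OCH3)2 in CH3OH opens the lactone of A10 to the methyl ester A11. The terminal methyl carbon of its 1,3-diketone (the former 7-methyl) then closes on the ester, and enolisation gives the aromatic chromene A12.
- **In its favour:** the pyran ring and its oxygen exist before ring C does, so the relation of pyran oxygen to butanoyl is fixed by connectivity. No protecting group and no fluoride step are needed, and the closure is a mild, chelation-assisted Claisen condensation. On these points it is the better.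
- **Against it here:** A10 needs its butanoyl group on a ring carbon that the usual electrophilic acylation of its hydroxypyranone precursor does not address. Closure through the α-methylene of the butanoyl group instead of the methyl group would misplace the substituents. The alkoxide can cleave the diketone, and the monocyclic 2H-pyran of A11 is free to open. A12 then needs the same two cross-bridging steps as in Alternative 1.
- **Comparison:** on the orientation of ring C it is the equal of the chosen plan. In convergence and step count it is the worse, because the ring B–ring C bond becomes a statistical cross-coupling instead of a homodimerisation.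

Key step: step 3

Remark: triketone and acylphloroglucinol units are written as one tautomer throughout, the descriptor (R) refers to the tautomer drawn, and 2-methylbenzene-1,3,5-triol is taken to be a catalogue compound.

## Route

Step 1
Reactants: 1 1-(2,4,6-trihydroxyphenyl)butan-1-one (two molecules per molecule of 2); 2 formaldehyde
Product: 3 bis(3-butanoyl-2,4,6-trihydroxyphenyl)methane
Conditions: 37% aq. CH2O (0.45 equiv per 1), 1 M aq. KOH (2 equiv), 0 °C to rt; then 1 M HCl; excess 1 recovered
Reagents that add atoms: 1-(2,4,6-trihydroxyphenyl)butan-1-one (the second molecule of 1), CCCC(=O)c1c(O)cc(O)cc1O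
Why: Base-mediated hydroxymethylation of the phloroglucinolate of 1 by 2, loss of water to an ortho-quinone methide and attack of a second molecule of 1 (methylene-bis condensation), so that two molecules of 1 and one of 2 give 3 and water; the two ring carbons of 1 are equivalent, so only one dimer can form, and the excess of 1 suppresses further bridging.

Step 2
Reactants: 3 bis(3-butanoyl-2,4,6-trihydroxyphenyl)methane; 4 di-tert-butylsilyl bis(trifluoromethanesulfonate)
Product: 5 di-tert-butylsilylene-bridged dimer (Si on the two oxygens para to butanoyl)
Conditions: t-Bu2Si(OTf)2 (1.05 equiv, slow addition), 2,6-lutidine, THF–DMF (0.02 M), −20 °C to rt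
Reagents that add atoms: none
Why: Cyclic silylene formation from a bisphenol and a silyl bis(triflate); the hydroxyls para to butanoyl are the most acidic, are not hydrogen-bonded to the ketone and have one unhindered flank, so the first Si–O bond should form there and the second should close the eight-membered dibenzodioxasilocine across the CH2 bridge, while dilution disfavours intermolecular silylation.

Step 3
Reactants: 5 di-tert-butylsilylene-bridged dimer; 6 3-methylbut-2-enal
Product: 8 silylene-bridged mono-chromene dimer, via ring C oxatriene dienone 7 (not isolated)
Conditions: 6 (0.8 equiv, slow addition), ethylenediammonium diacetate (20 mol%), toluene, 80 °C; recovered 5 recycled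
Reagents that add atoms: none
Why: Ethylenediammonium diacetate converts 6 into an iminium ion, which is attacked by the only free ring carbon of one phloroglucinol ring of 5 (Knoevenagel/Mannich-type formation of the C4a–C4 bond), and loss of the amine gives the 1-oxatriene 7, an ortho-quinone methide whose carbonyl oxygen is the former hydroxyl ortho to butanoyl. 7 closes by a thermally allowed disrotatory oxa-6π electrocyclisation that forms the O1–C2 bond and the six-membered pyran (formally a 6-endo closure), after which ring C is aromatic again. The closest known reaction type is the amine-salt-mediated formal [3+3] annulation of acylphloroglucinols and resorcinols with α,β-unsaturated aldehydes to 2,2-dimethyl-2H-chromenes. No stereocentre is formed, because C2 carries two methyl groups. The step needs oxygen regioselectivity, which the substrate secures: the other oxygen flanking the reacting carbon is locked in the dioxasilocine as a hindered silyl ether, and the second free hydroxyl ortho to butanoyl is not adjacent to the reacting carbon. It also needs mono-annulation of two equivalent rings, which the substrate does not secure; this is handled by limiting 6, stopping at partial conversion and recycling 5. An alcohol-free solvent and the bulky tert-butyl groups are chosen to keep the aryl silyl ether intact in the presence of the amine salt.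

Step 4
Reactants: 9 2-methylbenzene-1,3,5-triol; 10 acetic anhydride
Product: 11 1-(2,4,6-trihydroxy-3-methylphenyl)ethan-1-one
Conditions: Ac2O (1.05 equiv), MeSO3H, 50 °C; then ice–water
Reagents that add atoms: none
Why: Friedel–Crafts C-acetylation of the electron-rich triol (any O-acetate formed first should undergo Fries rearrangement in the acid medium); the two free ring carbons are equivalent and the first acyl group deactivates the ring towards a second.

Step 5
Reactants: 11 1-(2,4,6-trihydroxy-3-methylphenyl)ethan-1-one; 12 (2E)-1-bromo-3,7-dimethylocta-2,6-diene (geranyl bromide)
Product: 13 racemic 2-acetyl-4-geranyl-3,5-dihydroxy-4-methylcyclohexa-2,5-dien-1-one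
Conditions: NaOMe (2.0 equiv), MeOH, 0 °C; 12 (1.0 equiv), 0 °C to rt; then 1 M HCl
Reagents that add atoms: none
Why: Dearomative C-alkylation (SN2) of the phloroglucinolate at the methyl-bearing carbon, the reactivity that gives gem-dialkylated acylfilicinic-type triketones; the protic solvent favours C- over O-alkylation and the (E)-olefin of 12 is retained; the quaternary stereocentre is formed without control, as the racemate.

Step 6
Reactants: 13 racemic 2-acetyl-4-geranyl-3,5-dihydroxy-4-methylcyclohexa-2,5-dien-1-one
Product: 14 (4R)-2-acetyl-4-geranyl-3,5-dihydroxy-4-methylcyclohexa-2,5-dien-1-one
Conditions: preparative HPLC, amylose tris(3,5-dimethylphenylcarbamate) stationary phase, n-hexane/i-PrOH/CF3CO2H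
Reagents that add atoms: none
Why: Resolution of enantiomers by chromatography on a chiral stationary phase, with an acidic modifier to keep the enolised triketone neutral; no bond at the stereocentre is touched, the (R)-enantiomer is to be assigned by electronic circular dichroism against the calculated spectrum, and the quaternary centre cannot epimerise.

Step 7
Reactants: 8 silylene-bridged mono-chromene dimer; 15 N,N-dimethylmethyleneiminium iodide; 14 (4R)-2-acetyl-4-geranyl-3,5-dihydroxy-4-methylcyclohexa-2,5-dien-1-one
Product: 18 silylene-protected trimer, via ring B Mannich base 16 (not isolated), via ring B ortho-quinone methide 17 (not isolated)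
Conditions: 15 (1.0 equiv), MeCN, rt; then 14 (1.0 equiv), NaOAc (1.2 equiv), 70 °C
Reagents that add atoms: none
Why: Mannich aminomethylation at the only free aromatic carbon of 8, then loss of dimethylamine to the ortho-quinone methide 17 and Michael addition of the enolate carbon C6 of 14 (methylene bridging through a preformed Mannich base); because the one-carbon unit is consumed by 8 before 14 is added, 14 should never meet a free formaldehyde equivalent and cannot bridge with itself; the stereocentre of 14 is not involved and is retained.

Step 8
Reactants: 18 silylene-protected trimer
Product: 19 CNP0103039.1
Conditions: HF·pyridine, THF–pyridine, 0 °C to rt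
Reagents that add atoms: none
Why: Fluoride cleavage of the diaryloxysilylene, driven by Si–F bond formation with two phenols as leaving groups; the pyridine-buffered reagent should leave the chromene and geranyl olefins, the methylene bridges and the triketone untouched, and the stereocentre is not affected.

## Compound list

1 | 1-(2,4,6-trihydroxyphenyl)butan-1-one | CCCC(=O)c1c(O)cc(O)cc1O | starting material
2 | formaldehyde | C=O | starting material
3 | bis(3-butanoyl-2,4,6-trihydroxyphenyl)methane | CCCC(=O)c1c(O)cc(O)c(Cc2c(O)cc(O)c(C(=O)CCC)c2O)c1O | intermediate
4 | di-tert-butylsilyl bis(trifluoromethanesulfonate) | CC(C)(C)[Si](OS(=O)(=O)C(F)(F)F)(OS(=O)(=O)C(F)(F)F)C(C)(C)C | starting material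
5 | 1,1'-(6,6-di-tert-butyl-1,3,9,11-tetrahydroxy-12H-dibenzo[d,g][1,3,2]dioxasilocine-2,10-diyl)di(butan-1-one), the silylene of 3 on the two oxygens para to butanoyl | CCCC(=O)c1c(O)cc2O[Si](C(C)(C)C)(C(C)(C)C)Oc3cc(O)c(C(=O)CCC)c(O)c3Cc2c1O | intermediate
6 | 3-methylbut-2-enal | CC(C)=CC=O | starting material
7 | 1-oxatriene (ortho-quinone methide) of 5, not isolated: one ring is a cyclohexa-2,4-dien-1-one carrying a 3-methylbut-2-en-1-ylidene group on the carbon between the silyloxy carbon and the new carbonyl (the former hydroxyl ortho to butanoyl) | CCCC(=O)C1=C(O)C2=C(O[Si](C(C)(C)C)(C(C)(C)C)Oc3cc(O)c(C(=O)CCC)c(O)c3C2)C(=CC=C(C)C)C1=O | intermediate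
8 | silylene-bridged mono-chromene dimer: 5 in which one ring is fused to a 2,2-dimethyl-2H-pyran, the pyran oxygen being the former hydroxyl ortho to butanoyl and the pyran C4 standing on the carbon next to the silyloxy carbon | CCCC(=O)c1c2OC(C)(C)C=Cc2c4O[Si](C(C)(C)C)(C(C)(C)C)Oc3cc(O)c(C(=O)CCC)c(O)c3Cc4c1O | intermediate
9 | 2-methylbenzene-1,3,5-triol | Cc1c(O)cc(O)cc1O | starting material
10 | acetic anhydride | CC(=O)OC(C)=O | starting material
11 | 1-(2,4,6-trihydroxy-3-methylphenyl)ethan-1-one | CC(=O)c1c(O)cc(O)c(C)c1O | intermediate
12 | (2E)-1-bromo-3,7-dimethylocta-2,6-diene (geranyl bromide) | BrC/C=C(\C)CCC=C(C)C | starting material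
13 | racemic 2-acetyl-4-[(2E)-3,7-dimethylocta-2,6-dien-1-yl]-3,5-dihydroxy-4-methylcyclohexa-2,5-dien-1-one | C1=C(O)C(C)(C/C=C(\C)CCC=C(C)C)C(O)=C(C(C)=O)C1=O | intermediate
14 | (4R)-2-acetyl-4-[(2E)-3,7-dimethylocta-2,6-dien-1-yl]-3,5-dihydroxy-4-methylcyclohexa-2,5-dien-1-one | C1=C(O)[C@@](C)(C/C=C(\C)CCC=C(C)C)C(O)=C(C(C)=O)C1=O | intermediate
15 | N,N-dimethylmethyleneiminium iodide | C=[N+](C)C.[I-] | starting material
16 | Mannich base, not isolated: 8 with a (dimethylamino)methyl group on the free aromatic carbon of ring B | CCCC(=O)c1c2OC(C)(C)C=Cc2c4O[Si](C(C)(C)C)(C(C)(C)C)Oc3c(CN(C)C)c(O)c(C(=O)CCC)c(O)c3Cc4c1O | intermediate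
17 | ring B ortho-quinone methide, not isolated: formed from 16 by loss of dimethylamine, with an exocyclic methylene on the former free carbon and a carbonyl at the neighbouring former hydroxyl ortho to butanoyl | C=C1C(=O)C(C(=O)CCC)=C(O)C2=C1O[Si](C(C)(C)C)(C(C)(C)C)Oc1c(C2)c(O)c(C(=O)CCC)c3OC(C)(C)C=Cc13 | intermediate
18 | silylene-protected trimer: 8 whose ring B carbon is joined through CH2 to C6 of (4R)-ring A | CCCC(=O)c1c2OC(C)(C)C=Cc2c4O[Si](C(C)(C)C)(C(C)(C)C)Oc3c(CC5=C(O)[C@@](C)(C/C=C(\C)CCC=C(C)C)C(O)=C(C(C)=O)C5=O)c(O)c(C(=O)CCC)c(O)c3Cc4c1O | intermediate
19 | CNP0103039.1, (4R)-2-acetyl-6-{[3-butanoyl-5-[(8-butanoyl-5,7-dihydroxy-2,2-dimethyl-2H-chromen-6-yl)methyl]-2,4,6-trihydroxyphenyl]methyl}-4-[(2E)-3,7-dimethylocta-2,6-dien-1-yl]-3,5-dihydroxy-4-methylcyclohexa-2,5-dien-1-one | CCCC(=O)c1c(O)c(CC2=C(O)[C@@](C)(C/C=C(\C)CCC=C(C)C)C(O)=C(C(C)=O)C2=O)c(O)c(Cc2c(O)c3c(c(C(=O)CCC)c2O)OC(C)(C)C=C3)c1O | target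

## Step count and least certain steps

Total: 8 steps. Longest linear sequence: 5 steps (steps 1, 2, 3, 7, 8 from 1; equally steps 4, 5, 6, 7, 8 from 9).

**Step 3 (key step).** The most likely failure is loss of site control between the two equivalent rings: part of the material would be annulated twice while part of 5 stays unreacted. A second failure mode is erosion of the tether by the amine acetate at 80 °C, which would reopen the para oxygen to cyclisation and scramble the orientation. Condensation may also be slow, because the reacting carbon is flanked by a bulky silyloxy group.
- Fallback, setting out from 5 and returning at 8: C-prenylation of the same free carbon with 1-bromo-3-methylbut-2-ene and 1,8-diazabicyclo[5.4.0]undec-7-ene in THF would give the mono-prenylated silylene dimer F1. Dehydrogenative cyclisation of the ortho-prenylphenol with 2,3-dichloro-5,6-dicyano-1,4-benzoquinone in toluene then gives 8. The tether again decides which oxygen closes.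

**Step 2.** The silylene may bridge the wrong pair of oxygens (those between butanoyl and CH2), or silylation may run intermolecularly to oligomers, because several hydroxyls compete and an eight-membered ring must close.
- Fallback, setting out from 1 and returning at 5: the order is reversed. Two equivalents of 1 are joined first through their para oxygens with 4 (2,6-lutidine, DMF), where para selectivity on the monomer is dependable. This gives di-tert-butylbis(4-butanoyl-3,5-dihydroxyphenoxy)silane F2. The methylene bridge is then closed intramolecularly with 2 (as paraformaldehyde, catalytic piperidinium acetate, dilute THF, 40 °C). In F2 both carbons ortho to the silyloxy group are equivalent, so no regiochemical choice remains.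

**Step 5.** The electrophile may attack the unsubstituted ring carbon (rearomatising C-alkylation) or oxygen instead of the methyl-bearing carbon, and a second alkylation may follow. The dianion is ambident and the desired site is the more hindered one.
- Fallback, setting out from 11 and returning at 13: the free ring carbon is blocked first. N-Bromosuccinimide in MeCN at 0 °C would give 1-(3-bromo-2,4,6-trihydroxy-5-methylphenyl)ethan-1-one F3. Alkylation with 12 under the conditions of step 5 then gives racemic 2-acetyl-6-bromo-4-geranyl-3,5-dihydroxy-4-methylcyclohexa-2,5-dien-1-one F4. The bromine of this bromo-triketone is removed reductively with aqueous Na2SO3 in THF to give 13.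

**Step 7.** Elimination of dimethylamine from the Mannich base may be too slow at a temperature the silylene tolerates. Retro-Mannich transfer of the one-carbon unit to 14 may lead to self-bridging of ring A. The adduct may also cyclise with loss of water between the ring B hydroxyl and a ring A carbonyl.
- Fallback, setting out from 8 and returning at 18: the bridge carbon is introduced at the aldehyde oxidation level. Vilsmeier–Haack formylation of 8 (POCl3, DMF, EtOAc, 0 °C) would give the ring B aldehyde F5. An organocatalytic reductive Knoevenagel alkylation of 14 with F5 and diethyl 2,6-dimethyl-1,4-dihydropyridine-3,5-dicarboxylate (L-proline, CH2Cl2, rt) then gives 18 without any amine leaving group.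

## Further compounds

F1 | step 3 | mono-C-prenylated silylene dimer: 5 with a 3-methylbut-2-en-1-yl group on the free aromatic carbon of one ring | CCCC(=O)c1c(O)c(CC=C(C)C)c2O[Si](C(C)(C)C)(C(C)(C)C)Oc3cc(O)c(C(=O)CCC)c(O)c3Cc2c1O
F2 | step 2 | di-tert-butylbis(4-butanoyl-3,5-dihydroxyphenoxy)silane | CCCC(=O)c1c(O)cc(O[Si](C(C)(C)C)(C(C)(C)C)Oc2cc(O)c(C(=O)CCC)c(O)c2)cc1O
F3 | step 5 | 1-(3-bromo-2,4,6-trihydroxy-5-methylphenyl)ethan-1-one | CC(=O)c1c(O)c(Br)c(O)c(C)c1O
F4 | step 5 | racemic 2-acetyl-6-bromo-4-[(2E)-3,7-dimethylocta-2,6-dien-1-yl]-3,5-dihydroxy-4-methylcyclohexa-2,5-dien-1-one | BrC1=C(O)C(C)(C/C=C(\C)CCC=C(C)C)C(O)=C(C(C)=O)C1=O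
F5 | step 7 | ring B aldehyde: 8 with a formyl group on the free aromatic carbon of ring B | CCCC(=O)c1c2OC(C)(C)C=Cc2c4O[Si](C(C)(C)C)(C(C)(C)C)Oc3c(C=O)c(O)c(C(=O)CCC)c(O)c3Cc4c1O
A1 | alternative 1 | 5-(methoxymethoxy)-2,2-dimethyl-8-(trimethylsilyl)-2H-chromen-7-yl trifluoromethanesulfonate | COCOc1cc(OS(=O)(=O)C(F)(F)F)c([Si](C)(C)C)c2OC(C)(C)C=Cc12
A2 | alternative 1 | 7,8-didehydro-5-(methoxymethoxy)-2,2-dimethyl-2H-chromene (aryne) | COCOC1=CC#CC2=C1C=CC(C)(C)O2
A3 | alternative 1 | butanoic acid | CCCC(=O)O
A4 | alternative 1 | 8-butanoyl-7-hydroxy-5-(methoxymethoxy)-2,2-dimethyl-2H-chromene | CCCC(=O)c1c(O)cc(OCOC)c2C=CC(C)(C)Oc12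
A5 | alternative 2 | dimethyl 2-[(2E)-3,7-dimethylocta-2,6-dien-1-yl]-2-methylpropanedioate | COC(=O)C(C)(C/C=C(\C)CCC=C(C)C)C(=O)OC
A6 | alternative 2 | (2R,4E)-2-(methoxycarbonyl)-2,5,9-trimethyldeca-4,8-dienoic acid (half-ester) | OC(=O)[C@@](C)(C/C=C(\C)CCC=C(C)C)C(=O)OC
A7 | alternative 2 | methyl (2R,4E)-2-(1H-imidazole-1-carbonyl)-2,5,9-trimethyldeca-4,8-dienoate | O=C(n1ccnc1)[C@@](C)(C/C=C(\C)CCC=C(C)C)C(=O)OC
A8 | alternative 2 | pentane-2,4-dione | CC(=O)CC(C)=O
A9 | alternative 2 | (4R)-2-acetyl-4-[(2E)-3,7-dimethylocta-2,6-dien-1-yl]-3,5-dihydroxy-4-methylcyclohexa-2,5-dien-1-one (identical with 14) | C1=C(O)[C@@](C)(C/C=C(\C)CCC=C(C)C)C(O)=C(C(C)=O)C1=O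
A10 | alternative 3 | 8-butanoyl-2,2,7-trimethyl-2H,5H-pyrano[4,3-b]pyran-5-one | CCCC(=O)C1=C(C)OC(=O)C2=C1OC(C)(C)C=C2
A11 | alternative 3 | methyl 6-(2,4-dioxoheptan-3-yl)-2,2-dimethyl-2H-pyran-5-carboxylate | CCCC(=O)C(C(C)=O)C1=C(C(=O)OC)C=CC(C)(C)O1
A12 | alternative 3 | 8-butanoyl-5,7-dihydroxy-2,2-dimethyl-2H-chromene | CCCC(=O)c1c(O)cc(O)c2C=CC(C)(C)Oc12
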